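**Retrosynthetic overview**
- The last C–C bond is C3–C4 of ring B: an intramolecular vinylogous aldol addition of the benzylic carbon of a 6-benzyl-4-benzyloxy-2-pyranone to a benzoyl ketone. Both stereocentres arise here inside a chiral ammonium ion pair, and only O-debenzylation follows.
- The benzoyl ketone is not carried through the synthesis. It is stored as the benzoate of the phenol and moved onto the acetyl carbon by a Baker–Venkataraman shift in the same flask.
- The 2-pyranone is closed in that flask as well, by lactonisation of a δ-keto β-benzyloxy enoate made by γ-acylation of methyl (E)-3-(benzyloxy)but-2-enoate with an arylacetic acid.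
- The 1,2,3-trisubstituted arene comes from acyl-alkylation of 3-methoxybenzyne with tert-butyl acetoacetate.
- Ring order: ring A (bought as the aryne precursor), then the 2-pyranone, then ring B, the last two in one operation.

Which pseudoenantiomer of the cinchona-derived ammonium salt of step 6 gives the (3S,4S) series is fixed in a first screen, and the route is written for it.

**Route**

Step 1
Reactants: 1 3-methoxy-2-(trimethylsilyl)phenyl trifluoromethanesulfonate; 2 tert-butyl 3-oxobutanoate
Product: 4 tert-butyl 2-(2-acetyl-3-methoxyphenyl)acetate, via 3-methoxybenzyne 3 (not isolated)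
Conditions: CsF (2.5 equiv), MeCN, 80 °C
Reagents that add atoms: none
Why: Fluoride releases 3-methoxybenzyne, the enolate carbon of 2 adds at the aryne carbon remote from OMe, the aryl anion formed next to OMe attacks the ketone and the strained benzocyclobutenoxide opens, which places the acetyl group ortho to OMe and the CH2CO2tBu group next to it (aryne acyl-alkylation, a formal C–C σ-bond insertion).

Step 2
Reactants: 4 tert-butyl 2-(2-acetyl-3-methoxyphenyl)acetate
Product: 5 2-(2-acetyl-3-hydroxyphenyl)acetic acid
Conditions: BCl3 (3 equiv), CH2Cl2, −78 → 0 °C; H2O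
Reagents that add atoms: none
Why: BCl3 binds between the acetyl oxygen and the neighbouring methoxy oxygen and cleaves that methyl ether, and it also cleaves the tert-butyl ester by an SN1-type path, so one Lewis-acid dealkylation frees both the phenol that will carry the benzoyl group and the acid needed for chain extension.

Step 3
Reactants: 6 methyl but-2-ynoate; 7 benzyl alcohol
Product: 8 methyl (2E)-3-(benzyloxy)but-2-enoate
Conditions: PMe3 (10 mol%), CH2Cl2, 25 °C
Reagents that add atoms: none
Why: Trimethylphosphine adds to the ynoate and the alkoxide then adds in conjugate fashion (phosphine-catalysed oxa-Michael addition), giving the E enol ether in which benzyloxy is trans to the ester and the methyl group is cis to it, as needed for γ-deprotonation and later lactonisation.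

Step 4
Reactants: 5 2-(2-acetyl-3-hydroxyphenyl)acetic acid; 8 methyl (2E)-3-(benzyloxy)but-2-enoate
Product: 11 methyl (2E)-6-(2-acetyl-3-hydroxyphenyl)-3-(benzyloxy)-5-oxohex-2-enoate, via acyl imidazolide 9 (not isolated), via lithium dienolate 10 (not isolated)
Conditions: 5, 1,1'-carbonyldiimidazole (1.05 equiv), THF, 0 °C; added to 8 (3.5 equiv), LiN(iPr)2 (3.4 equiv), THF, −78 → −40 °C; AcOH
Reagents that add atoms: none
Why: The lithium dienolate of the β-alkoxy enoate is acylated at its terminal (γ) carbon by the acyl imidazolide (vinylogous Claisen acylation, the usual entry to precursors of 6-substituted 4-alkoxy-2-pyranones), excess dienolate takes up the phenol proton and the acidic proton of the product, and the E double bond is kept.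

Step 5
Reactants: 11 methyl (2E)-6-(2-acetyl-3-hydroxyphenyl)-3-(benzyloxy)-5-oxohex-2-enoate; 12 benzoyl chloride
Product: 13 methyl (2E)-6-[2-acetyl-3-(benzoyloxy)phenyl]-3-(benzyloxy)-5-oxohex-2-enoate
Conditions: Et3N (1.3 equiv), DMAP (5 mol%), CH2Cl2, 0 °C
Reagents that add atoms: none
Why: The phenol is the most acidic site and is acylated selectively (DMAP-catalysed O-acylation), which stores the future C3–phenyl ketone as an ester exactly ortho to the acetyl group.

Step 6 (key step)
Reactants: 13 methyl (2E)-6-[2-acetyl-3-(benzoyloxy)phenyl]-3-(benzyloxy)-5-oxohex-2-enoate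
Product: 16 (3S,4S)-4-[4-(benzyloxy)-2-oxo-2H-pyran-6-yl]-3,8-dihydroxy-3-phenyl-3,4-dihydronaphthalen-1(2H)-one, via pyranone benzoate 14 (not isolated), via hydroxyaryl diketone 15 (not isolated)
Conditions: N-(9-anthracenylmethyl)cinchonidinium or -cinchoninium bromide (10 mol%, the pseudoenantiomer that leads to the 3S,4S series), Cs2CO3 (3 equiv), 4 Å MS, PhMe (0.01 M), 0 → 25 °C; AcOH
Reagents that add atoms: none
Why: Proposed new method: under solid–liquid phase transfer the carbonate first closes the 2-pyranone by enolate O-acylation of the δ-keto enoate (the known closure to 4-alkoxy-2-pyranones, methanol being held by the sieves), then the acetyl enolate takes the benzoyl group from the neighbouring phenol ester through a six-membered transition state (Baker–Venkataraman O→C acyl shift, known under phase-transfer conditions), and finally the benzylic C–H between the arene and the O-benzyl pyranone, the only carbon acid that can reach the new ketone, closes ring B by a six-membered vinylogous aldol addition inside the ion pair with the chosen cinchona-ammonium cation, whose C9–OH hydrogen-bonds the 1,3-dicarbonyl and shields one carbonyl face so that C3 is set as S, while C4 follows as S because the half-chair transition state and the product both prefer phenyl pseudo-equatorial and the pyranone pseudo-axial away from the peri C5–H (OH and pyranone trans, C4 remaining epimerisable under the conditions and settling on this isomer); the closest known reactions are cinchona-ammonium phase-transfer aldol and enolate cyclisations and the biosynthetic aldol that closes this ring.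

Step 7
Reactants: 16 (3S,4S)-4-[4-(benzyloxy)-2-oxo-2H-pyran-6-yl]-3,8-dihydroxy-3-phenyl-3,4-dihydronaphthalen-1(2H)-one
Product: 17 (3S,4S)-3,8-dihydroxy-4-(4-hydroxy-2-oxo-2H-pyran-6-yl)-3-phenyl-3,4-dihydronaphthalen-1(2H)-one
Conditions: H2 (1 atm), Pd/C, EtOAc, 25 °C
Reagents that add atoms: none
Why: Catalytic hydrogenolysis cleaves the benzyl–oxygen bond of the vinylogous ester under neutral conditions that neither enolise C4 nor reverse the aldol, so both stereocentres pass through unchanged.

**Compound list**
1 | 3-methoxy-2-(trimethylsilyl)phenyl trifluoromethanesulfonate | COc1cccc(OS(=O)(=O)C(F)(F)F)c1[Si](C)(C)C | starting material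
2 | tert-butyl 3-oxobutanoate | CC(=O)CC(=O)OC(C)(C)C | starting material
3 | 3-methoxybenzyne (3-methoxy-1,2-didehydrobenzene) | COC1=CC=CC#C1 | intermediate
4 | tert-butyl 2-(2-acetyl-3-methoxyphenyl)acetate | CC(=O)c1c(OC)cccc1CC(=O)OC(C)(C)C | intermediate
5 | 2-(2-acetyl-3-hydroxyphenyl)acetic acid | CC(=O)c1c(O)cccc1CC(=O)O | intermediate
6 | methyl but-2-ynoate | CC#CC(=O)OC | starting material
7 | benzyl alcohol | OCc1ccccc1 | starting material
8 | methyl (2E)-3-(benzyloxy)but-2-enoate | C/C(OCc1ccccc1)=C\C(=O)OC | intermediate
9 | 1-[(2-acetyl-3-hydroxyphenyl)acetyl]-1H-imidazole | CC(=O)c1c(O)cccc1CC(=O)n1ccnc1 | intermediate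
10 | lithium 3-(benzyloxy)-1-methoxybuta-1,3-dien-1-olate | [Li+].[O-]C(OC)=CC(=C)OCc1ccccc1 | intermediate
11 | methyl (2E)-6-(2-acetyl-3-hydroxyphenyl)-3-(benzyloxy)-5-oxohex-2-enoate | CC(=O)c1c(O)cccc1CC(=O)C/C(OCc2ccccc2)=C\C(=O)OC | intermediate
12 | benzoyl chloride | O=C(Cl)c1ccccc1 | starting material
13 | methyl (2E)-6-[2-acetyl-3-(benzoyloxy)phenyl]-3-(benzyloxy)-5-oxohex-2-enoate | CC(=O)c1c(OC(=O)c2ccccc2)cccc1CC(=O)C/C(OCc3ccccc3)=C\C(=O)OC | intermediate
14 | 2-acetyl-3-{[4-(benzyloxy)-2-oxo-2H-pyran-6-yl]methyl}phenyl benzoate | CC(=O)c1c(OC(=O)c2ccccc2)cccc1Cc3cc(OCc4ccccc4)cc(=O)o3 | intermediate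
15 | 1-(2-{[4-(benzyloxy)-2-oxo-2H-pyran-6-yl]methyl}-6-hydroxyphenyl)-3-phenylpropane-1,3-dione | O=C(CC(=O)c1ccccc1)c2c(O)cccc2Cc3cc(OCc4ccccc4)cc(=O)o3 | intermediate
16 | (3S,4S)-4-[4-(benzyloxy)-2-oxo-2H-pyran-6-yl]-3,8-dihydroxy-3-phenyl-3,4-dihydronaphthalen-1(2H)-one | O=C1C[C@@](O)(c2ccccc2)[C@@H](c2cc(OCc3ccccc3)cc(=O)o2)c2cccc(O)c21 | intermediate
17 | (3S,4S)-3,8-dihydroxy-4-(4-hydroxy-2-oxo-2H-pyran-6-yl)-3-phenyl-3,4-dihydronaphthalen-1(2H)-one | O=C1C[C@@](O)(c2ccccc2)[C@@H](c2cc(O)cc(=O)o2)c2cccc(O)c21 | target

**Step count and risks**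

Total steps: 7. Longest linear sequence: 6 (steps 1, 2, 4, 5, 6, 7 from 1).

Three steps most likely to fail:

Step 6. The cascade can fail in four ways:
- methanol can strip the benzoate before the acyl shift;
- the keto-enoate can condense with the acetyl group before lactonisation;
- the ion pair may give poor enantioselectivity;
- the aldol can reverse on long exposure to base.

Fallback (classical resolution, setting out from 13 and coming back at 17): 13 is run through the same base cascade with Bu4NBr in place of the chiral salt. This gives the racemic trans benzyl ether, a 1:1 mixture of 16 and its (3R,4R) enantiomer F1. Hydrogenolysis as in step 7 gives racemic 17, a 1:1 mixture of 17 and its (3R,4R) enantiomer F2. The acidic pyranone OH is then used for salt formation with 1-phenylethanamine (the enantiomer that brings the 3S,4S isomer out of solution). The less soluble 1-phenylethanaminium 4-pyranolate salt of (3S,4S)-17 F3 is crystallised from EtOH/EtOAc and acidified with aqueous citric acid to release 17.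

Step 4. The strongly basic dienolate meets a free phenol, an enolisable acetyl group and an acidic acyl imidazolide, so Dieckmann-type closure to a naphthalenediol or α-acylation can compete.

Fallback (base-free acylation in a changed order, setting out from 5 and coming back at 13): 5 is first benzoylated with 12 (pyridine, CH2Cl2, 0 °C) to 2-[2-acetyl-3-(benzoyloxy)phenyl]acetic acid F4. Oxalyl chloride (cat. DMF, CH2Cl2) converts it into 2-acetyl-3-(2-chloro-2-oxoethyl)phenyl benzoate F5. Separately, 8 is converted with LiN(iPr)2 and Me3SiCl (THF, −78 °C) into {[3-(benzyloxy)-1-methoxybuta-1,3-dien-1-yl]oxy}trimethylsilane F6. F5 and F6 are combined without base (CH2Cl2, −78 → 0 °C, vinylogous Mukaiyama acylation at the terminal carbon) to give 13 directly, bypassing 11 and step 5.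

Step 7. Hydrogenation may touch the pyranone double bonds or the tertiary benzylic C–O bond.

Fallback (non-reductive cleavage, setting out from 16 and coming back at 17): the benzyl ether is removed with BCl3 and pentamethylbenzene as cation scavenger (CH2Cl2, −78 °C). No new compound is made.

Further compounds
F1 | step 6 | racemic trans benzyl ether, 1:1 mixture of 16 and its (3R,4R) enantiomer | O=C1C[C@@](O)(c2ccccc2)[C@@H](c2cc(OCc3ccccc3)cc(=O)o2)c2cccc(O)c21.O=C1C[C@](O)(c2ccccc2)[C@H](c2cc(OCc3ccccc3)cc(=O)o2)c2cccc(O)c21
F2 | step 6 | racemic 17, 1:1 mixture of 17 and its (3R,4R) enantiomer | O=C1C[C@@](O)(c2ccccc2)[C@@H](c2cc(O)cc(=O)o2)c2cccc(O)c21.O=C1C[C@](O)(c2ccccc2)[C@H](c2cc(O)cc(=O)o2)c2cccc(O)c21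
F3 | step 6 | 1-phenylethanaminium 4-pyranolate salt of (3S,4S)-17 (stereochemistry of the enantiopure amine not shown) | O=C1C[C@@](O)(c2ccccc2)[C@@H](c2cc([O-])cc(=O)o2)c2cccc(O)c21.CC([NH3+])c1ccccc1
F4 | step 4 | 2-[2-acetyl-3-(benzoyloxy)phenyl]acetic acid | CC(=O)c1c(OC(=O)c2ccccc2)cccc1CC(=O)O
F5 | step 4 | 2-acetyl-3-(2-chloro-2-oxoethyl)phenyl benzoate | CC(=O)c1c(OC(=O)c2ccccc2)cccc1CC(=O)Cl
F6 | step 4 | {[3-(benzyloxy)-1-methoxybuta-1,3-dien-1-yl]oxy}trimethylsilane | C=C(OCc1ccccc1)C=C(OC)O[Si](C)(C)C
F0 | step 7 | none | none
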